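**Strategy**

Ring B (C5–C10) with its C7=C8 alkene, C8 methyl, oxygenated C9 and the C4 carbon on C5 is (S)-carvone, whose isopropenyl group is C4 plus both C4 methyls; everything rests on cutting ring A at the C3–C4 bond. The key step adds a hydrogen atom to the isopropenyl CH2 and lets the tertiary C4 radical attack a C3 aldehyde, which in one operation closes ring A, creates the gem-dimethyl quaternary C4 and the equatorial C3 carbinol, and locks the trans-decalin. Its precursor is a carvone-derived enone bearing the C5 isopropenyl group and, on quaternary C10, a methyl and a trans 3-oxopropyl arm. Side chain, C9–H and the C32 ester follow.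

Key step: step 4

Remarks: labdane numbering (C1–C20) is used for all bicyclic compounds. The acyl residue is taken as 32-hydroxydotriacontanoyl (31 CH2 groups between the carbonyl carbon and the terminal oxygen). TBS = tert-butyldimethylsilyl, PMB = 4-methoxybenzyl, IPNBSH = N-isopropylidene-N′-(2-nitrobenzenesulfonyl)hydrazine. Compound 3 is carried as a mixture of epimers at the methylated carbon, because that centre becomes planar again in step 2.

**Route**

Step 1
Reactants: 1 (S)-(+)-carvone
Product: 3 6-methylcarvone (epimer mixture at the new centre; C5 as in carvone), via lithium dienolate 2 (not isolated)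
Conditions: LDA (1.1 equiv), THF, −78 °C; MeI, −78 → 0 °C
Reagents that add atoms: iodomethane, CI
Why: Kinetic deprotonation of the enone by LDA takes place at the α′ methylene and the cross-conjugated lithium dienolate is C-methylated (enolate alkylation); the configuration of the new centre is irrelevant because it becomes sp2 again in step 2.

Step 2
Reactants: 3 6-methylcarvone; 4 propargyl bromide
Product: 6 (5R,6R)-2,6-dimethyl-5-(prop-1-en-2-yl)-6-(prop-2-ynyl)cyclohex-2-en-1-one (propargyl trans to isopropenyl), via lithium enolate 5 (not isolated)
Conditions: LDA (1.2 equiv), THF, −78 → −20 °C; DMPU, propargyl bromide, −78 → 0 °C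
Reagents that add atoms: none
Why: A second α′ enolisation gives the tetrasubstituted enolate, and enolate alkylation by the reactive propargylic bromide should occur on the face anti to the neighbouring isopropenyl group, as allylic halides are known to do on this enolate, which sets quaternary C10 with the new arm trans to the isopropenyl group.

Step 3
Reactants: 6 propargyl enone
Product: 7 keto aldehyde (the propargyl group of 6 turned into a CH2CH2CHO arm; configuration unchanged)
Conditions: CpRu(MeCN)3PF6 (5 mol%), 5,5′-bis(trifluoromethyl)-2,2′-bipyridine (5 mol%), NMP/H2O 4:1, 25 °C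
Reagents that add atoms: water, O
Why: Ruthenium-catalysed anti-Markovnikov alkyne hydration runs through a metal vinylidene that only a terminal alkyne can form, so water is delivered to the terminal carbon to give the aldehyde while the ketone, the enone and the isopropenyl group are left alone.

Step 4
Reactants: 7 keto aldehyde
Product: 8 ent-3β-hydroxy-11-nordrim-7-en-9-one (trans-decalin; C3–OH equatorial and cis to the C10 methyl; H5 trans to the C10 methyl)
Conditions: Fe(acac)3 (0.3 equiv), PhSiH3 (2.5 equiv), degassed EtOH (0.02 M), 60 °C
Reagents that add atoms: none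
Why: Proposed new method: an iron hydride formed from Fe(acac)3 and PhSiH3 should transfer a hydrogen atom to the CH2 terminus of the isopropenyl group, and the tertiary C4 radical then adds to the aldehyde carbon C3, after which the alkoxy radical is reduced by divalent iron and protonated by ethanol, which drains the reversible addition forward (HAT-initiated reductive alkene–aldehyde cyclisation). The closest known reaction types are the iron-hydride HAT reductive cyclisation of alkene-tethered ketones to hindered tertiary alcohols and the tin-mediated 6-exo cyclisation of alkyl radicals onto aldehydes; an aldehyde acceptor beside a spectator enone has not been shown. Ring A is the only ring closed, 6-exo-trig onto C=O through a chair, and the trans ring fusion follows from the existing C5 and C10 centres, whose radical-bearing and aldehyde-bearing arms are trans-diequatorial on ring B. The one new stereocentre, C3, is set by that chair with the carbonyl oxygen pseudo-equatorial, away from the axial hydrogens on C1 and C5, which gives the equatorial alcohol cis to the C10 methyl. The step needs hydrogen-atom transfer to the electron-neutral 1,1-disubstituted alkene and not to the electron-poor trisubstituted enone alkene, which alkene electronics secure, and it needs ring closure to outrun reduction of the radical, which dilution secures, as does the fact that attack on C7 or C9 would give four-membered rings.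

Step 5
Reactants: 8 hydroxy enone
Product: 9 C3 TBS ether of 8
Conditions: TBSOTf (1.3 equiv), 2,6-lutidine, CH2Cl2, −78 → 0 °C
Reagents that add atoms: tert-butyldimethylsilyl triflate, CC(C)(C)[Si](C)(C)OS(=O)(=O)C(F)(F)F
Why: Silylation of the hindered secondary alcohol with a silyl triflate and a non-nucleophilic pyridine base is standard, and the enone, which has no α′ hydrogen, is not enolised under these conditions.

Step 6
Reactants: 10 but-3-yn-1-ol
Product: 11 tert-butyl(but-3-ynyloxy)dimethylsilane
Conditions: TBSCl, imidazole, CH2Cl2, 0 °C → rt
Reagents that add atoms: tert-butyldimethylsilyl chloride, CC(C)(C)[Si](C)(C)Cl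
Why: Imidazole-promoted silylation of an unhindered primary alcohol is routine and masks the hydroxyl against the organoaluminium reagent of step 7.

Step 7
Reactants: 11 silyl ether of but-3-yn-1-ol
Product: 14 (E)-5-(tert-butyldimethylsilyloxy)-3-methylpent-2-en-1-ol, via alkenyldimethylalane 12 (not isolated), via lithium alkenylalanate 13 (not isolated)
Conditions: Me3Al (2 equiv), Cp2ZrCl2 (0.2 equiv), CH2Cl2, 0 °C → rt; volatiles removed; n-BuLi, hexane/THF, 0 °C; (CH2O)n, rt; aqueous work-up
Reagents that add atoms: trimethylaluminium, C[Al](C)C; paraformaldehyde (as formaldehyde), C=O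
Why: Zirconium-catalysed carboalumination adds methyl and aluminium syn across the terminal alkyne with methyl on the internal carbon, and the derived lithium alanate is hydroxymethylated by formaldehyde with retention, which fixes the E geometry of the future C13=C14 alkene.

Step 8
Reactants: 14 allylic alcohol
Product: 16 tert-butyl{[(E)-5-(4-methoxybenzyloxy)-3-methylpent-3-enyl]oxy}dimethylsilane, via sodium alkoxide 15 (not isolated)
Conditions: NaH, THF/DMF, 0 °C; PMBCl, n-Bu4NI (cat.), rt
Reagents that add atoms: 4-methoxybenzyl chloride, COc1ccc(CCl)cc1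
Why: Williamson etherification of the primary allylic alkoxide with the activated benzylic chloride is reliable and leaves the primary silyl ether untouched.

Step 9
Reactants: 16 PMB/TBS diether
Product: 17 (E)-5-(4-methoxybenzyloxy)-3-methylpent-3-en-1-ol
Conditions: TBAF, THF, 0 °C → rt
Reagents that add atoms: none
Why: Fluoride cleaves the silicon–oxygen bond selectively, and the PMB ether and the alkene are inert to it.

Step 10
Reactants: 17 homoallylic alcohol
Product: 18 (E)-5-iodo-3-methylpent-2-enyl 4-methoxybenzyl ether
Conditions: PPh3, imidazole, I2, CH2Cl2, 0 °C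
Reagents that add atoms: iodine, II
Why: Appel-type iodination converts the primary alcohol into the iodide by SN2 displacement of the alkoxyphosphonium ion without touching the allylic ether or the alkene.

Step 11
Reactants: 9 silyl-protected enone; 18 homoallylic iodide
Product: 20 C9 tertiary allylic alcohol carrying the C11–C16 chain (OH cis to the C10 methyl as drawn), via alkyllithium 19 (not isolated)
Conditions: 18 (1.5 equiv), t-BuLi (3.0 equiv), Et2O/pentane, −78 °C; then 9, −78 → −40 °C; H2O
Reagents that add atoms: none
Why: Iodine–lithium exchange with two equivalents of t-BuLi at −78 °C gives the primary alkyllithium, which should add 1,2 to the C9 carbonyl (no α′ hydrogen) from the face anti to the axial C10 methyl, as alkyllithiums do with 2,6,6-trisubstituted cyclohex-2-enones; the C9 configuration does not matter because this centre becomes sp2 in step 12.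

Step 12
Reactants: 20 tertiary allylic alcohol
Product: 21 3-O-TBS-15-O-PMB ent-3β,15-dihydroxylabda-8,13E-dien-7-one
Conditions: pyridinium chlorochromate, [C5H5NH][CrO3Cl] (2.5 equiv), Celite, CH2Cl2, rt
Reagents that add atoms: pyridinium chlorochromate (one of its oxo oxygens becomes the C7 carbonyl oxygen), [O-][Cr](=O)(=O)Cl.c1cc[nH+]cc1
Why: In this Babler–Dauben oxidative transposition the tertiary allylic chromate ester undergoes a [3,3] shift to the secondary C7 chromate, which is oxidised to the enone with a tetrasubstituted C8=C9 alkene, and silyl and PMB ethers tolerate the reagent.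

Step 13
Reactants: 21 enone
Product: 22 3-O-TBS-15-O-PMB ent-labda-8,13E-diene-3β,7,15-triol with the free C7–OH on the face of the C10 methyl (7R)
Conditions: NaBH4, CeCl3·7H2O, MeOH, −78 → −40 °C
Reagents that add atoms: none
Why: Luche reduction gives clean 1,2-reduction, and axial hydride delivery from the face opposite the C10 methyl should place the new C7 hydroxyl pseudo-equatorial, on the same face as that methyl.

Step 14
Reactants: 22 allylic alcohol
Product: 25 3-O-TBS-15-O-PMB ent-labda-7,13E-diene-3β,15-diol, via hydrazone adduct 23 (not isolated), via allylic diazene 24 (not isolated)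
Conditions: IPNBSH, PPh3, DEAD, THF, 0 → 23 °C; then CF3CH2OH/H2O 1:1, 23 °C
Reagents that add atoms: none
Why: Mitsunobu alkylation of the acidic sulfonylhydrazone nitrogen inverts C7, hydrolysis of the hydrazone and loss of arenesulfinic acid give the allylic diazene, and its retro-ene loss of N2 transfers hydrogen suprafacially from the C7 face to C9, so that H9 ends up anti to the C10 methyl and the alkene moves to C7=C8 (reductive allylic transposition).

Step 15
Reactants: 25 PMB ether
Product: 26 3-O-TBS ent-labda-7,13E-diene-3β,15-diol (free C15–OH)
Conditions: DDQ (1.2 equiv), CH2Cl2/pH 7 buffer 10:1, 0 °C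
Reagents that add atoms: none
Why: Oxidative cleavage of the PMB ether by DDQ runs through the stabilised benzylic cation and spares the silyl ether and both trisubstituted alkenes when it is done cold and buffered.

Step 16
Reactants: 27 16-bromohexadecanoic acid
Product: 28 16-bromohexadecan-1-ol
Conditions: BH3·THF (1.5 equiv), THF, 0 °C → rt; then H2O
Reagents that add atoms: none
Why: Borane reduces the carboxylic acid chemoselectively through the acyloxyborane and leaves the primary bromide untouched.

Step 17
Reactants: 28 bromo alcohol
Product: 29 (16-bromohexadecyloxy)(tert-butyl)dimethylsilane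
Conditions: TBSCl, imidazole, CH2Cl2/DMF, rt
Reagents that add atoms: tert-butyldimethylsilyl chloride, CC(C)(C)[Si](C)(C)Cl
Why: Standard silylation of a primary alcohol gives an ether that withstands Grignard formation and is removed at the end together with the C3 silyl ether.

Step 18
Reactants: 29 silyloxy bromide; 27 16-bromohexadecanoic acid
Product: 32 32-(tert-butyldimethylsilyloxy)dotriacontanoic acid, via Grignard reagent 30 (not isolated), via chloromagnesium carboxylate 31 (not isolated)
Conditions: 29, Mg, THF, 45 °C; separately 27, MeMgCl (1.0 equiv), THF, −20 °C; combine, Li2CuCl4 (3 mol%), −20 → 0 °C; cold dilute HCl to pH 3–4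
Reagents that add atoms: none
Why: Copper-catalysed sp3–sp3 cross-coupling of the Grignard reagent with the primary bromide of the pre-formed magnesium carboxylate, whose carboxylate group is inert to the organometallic, joins the two C16 halves.

Step 19
Reactants: 26 allylic alcohol; 32 silyloxy acid
Product: 33 bis-silylated ester (C15 ester of 26 with 32)
Conditions: 32 (1.2 equiv), DCC, DMAP (cat.), CH2Cl2, 0 °C → rt
Reagents that add atoms: none
Why: Steglich esterification acylates the unhindered primary allylic C15 hydroxyl under neutral conditions that neither ionise the allylic system nor disturb the silyl ethers.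

Step 20
Reactants: 33 bis-silylated ester
Product: 34 target, (13E)-ent-3β-hydroxylabda-7,13-dien-15-yl 32-hydroxydotriacontanoate (3R,5S,9R,10S)
Conditions: HF·pyridine, pyridine, THF, 0 °C → rt
Reagents that add atoms: none
Why: Buffered hydrogen fluoride–pyridine cleaves both silyl ethers by fluoride attack at silicon, while the allylic ester, the alkenes and the stereocentres are inert to it.

**Compound list**

1 | (S)-(+)-carvone | CC1=CC[C@@H](CC1=O)C(C)=C | starting material
2 | lithium cross-conjugated dienolate of carvone (formed in the flask) | [Li+].CC1=CC[C@@H](C=C1[O-])C(C)=C | intermediate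
3 | 6-methylcarvone, mixture of epimers at the methylated carbon | CC1=CC[C@H](C(C)=C)C(C)C1=O | intermediate
4 | propargyl bromide | BrCC#C | starting material
5 | lithium enolate of 3 (formed in the flask) | [Li+].CC1=CC[C@H](C(C)=C)C(C)=C1[O-] | intermediate
6 | (5R,6R)-2,6-dimethyl-5-(prop-1-en-2-yl)-6-(prop-2-ynyl)cyclohex-2-en-1-one, propargyl trans to isopropenyl | CC1=CC[C@H](C(C)=C)[C@@](C)(CC#C)C1=O | intermediate
7 | keto aldehyde, 3-oxopropyl arm trans to isopropenyl | CC1=CC[C@H](C(C)=C)[C@@](C)(CCC=O)C1=O | intermediate
8 | ent-3β-hydroxy-11-nordrim-7-en-9-one, trans-decalin, equatorial C3–OH cis to the C10 methyl | CC1=CC[C@@H]2C(C)(C)[C@H](O)CC[C@@]2(C)C1=O | intermediate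
9 | C3 TBS ether of 8 | CC1=CC[C@@H]2C(C)(C)[C@H](O[Si](C)(C)C(C)(C)C)CC[C@@]2(C)C1=O | intermediate
10 | but-3-yn-1-ol | C#CCCO | starting material
11 | tert-butyl(but-3-ynyloxy)dimethylsilane | C#CCCO[Si](C)(C)C(C)(C)C | intermediate
12 | (E)-alkenyldimethylalane from syn carboalumination of 11 (formed in the flask) | C[Al](C)/C=C(\C)CCO[Si](C)(C)C(C)(C)C | intermediate
13 | lithium butyl(dimethyl)alkenylalanate (formed in the flask) | [Li+].CCCC[Al-](C)(C)/C=C(\C)CCO[Si](C)(C)C(C)(C)C | intermediate
14 | (E)-5-(tert-butyldimethylsilyloxy)-3-methylpent-2-en-1-ol | OC/C=C(\C)CCO[Si](C)(C)C(C)(C)C | intermediate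
15 | sodium alkoxide of 14 (formed in the flask) | [Na+].[O-]C/C=C(\C)CCO[Si](C)(C)C(C)(C)C | intermediate
16 | tert-butyl{[(E)-5-(4-methoxybenzyloxy)-3-methylpent-3-enyl]oxy}dimethylsilane | COc1ccc(COC/C=C(\C)CCO[Si](C)(C)C(C)(C)C)cc1 | intermediate
17 | (E)-5-(4-methoxybenzyloxy)-3-methylpent-3-en-1-ol | COc1ccc(COC/C=C(\C)CCO)cc1 | intermediate
18 | (E)-5-iodo-3-methylpent-2-enyl 4-methoxybenzyl ether | COc1ccc(COC/C=C(\C)CCI)cc1 | intermediate
19 | (E)-5-(4-methoxybenzyloxy)-3-methylpent-3-enyllithium (formed in the flask) | [Li]CC/C(C)=C/COCc1ccc(OC)cc1 | intermediate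
20 | C9 tertiary allylic alcohol with 3-OTBS and the PMB-protected C11–C16 chain, C9–OH cis to the C10 methyl | CC1=CC[C@@H]2C(C)(C)[C@H](O[Si](C)(C)C(C)(C)C)CC[C@@]2(C)[C@@]1(O)CC/C(C)=C/COCc3ccc(OC)cc3 | intermediate
21 | 3-O-TBS-15-O-PMB ent-3β,15-dihydroxylabda-8,13E-dien-7-one | CC=1C(=O)C[C@@H]2C(C)(C)[C@H](O[Si](C)(C)C(C)(C)C)CC[C@@]2(C)C=1CC/C(C)=C/COCc3ccc(OC)cc3 | intermediate
22 | 3-O-TBS-15-O-PMB ent-labda-8,13E-diene-3β,7,15-triol, free C7–OH (7R) on the face of the C10 methyl | CC=1[C@H](O)C[C@@H]2C(C)(C)[C@H](O[Si](C)(C)C(C)(C)C)CC[C@@]2(C)C=1CC/C(C)=C/COCc3ccc(OC)cc3 | intermediate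
23 | C7 N-(2-nitrobenzenesulfonyl) acetone hydrazone adduct, C7 inverted (formed in the flask) | CC=1[C@@H](N(N=C(C)C)S(=O)(=O)c4ccccc4[N+](=O)[O-])C[C@@H]2C(C)(C)[C@H](O[Si](C)(C)C(C)(C)C)CC[C@@]2(C)C=1CC/C(C)=C/COCc3ccc(OC)cc3 | intermediate
24 | C7 allylic diazene, nitrogen anti to the C10 methyl (formed in the flask) | CC=1[C@@H](N=N)C[C@@H]2C(C)(C)[C@H](O[Si](C)(C)C(C)(C)C)CC[C@@]2(C)C=1CC/C(C)=C/COCc3ccc(OC)cc3 | intermediate
25 | 3-O-TBS-15-O-PMB ent-labda-7,13E-diene-3β,15-diol | CC1=CC[C@@H]2C(C)(C)[C@H](O[Si](C)(C)C(C)(C)C)CC[C@@]2(C)[C@@H]1CC/C(C)=C/COCc3ccc(OC)cc3 | intermediate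
26 | 3-O-TBS ent-labda-7,13E-diene-3β,15-diol | CC1=CC[C@@H]2C(C)(C)[C@H](O[Si](C)(C)C(C)(C)C)CC[C@@]2(C)[C@@H]1CC/C(C)=C/CO | intermediate
27 | 16-bromohexadecanoic acid | OC(=O)CCCCCCCCCCCCCCCBr | starting material
28 | 16-bromohexadecan-1-ol | OCCCCCCCCCCCCCCCCBr | intermediate
29 | (16-bromohexadecyloxy)(tert-butyl)dimethylsilane | CC(C)(C)[Si](C)(C)OCCCCCCCCCCCCCCCCBr | intermediate
30 | 16-(tert-butyldimethylsilyloxy)hexadecylmagnesium bromide (formed in the flask) | CC(C)(C)[Si](C)(C)OCCCCCCCCCCCCCCCC[Mg]Br | intermediate
31 | chloromagnesium 16-bromohexadecanoate (formed in the flask) | Cl[Mg]OC(=O)CCCCCCCCCCCCCCCBr | intermediate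
32 | 32-(tert-butyldimethylsilyloxy)dotriacontanoic acid | OC(=O)CCCCCCCCCCCCCCCCCCCCCCCCCCCCCCCO[Si](C)(C)C(C)(C)C | intermediate
33 | 3-O-TBS ent-3β-hydroxylabda-7,13E-dien-15-yl 32-(tert-butyldimethylsilyloxy)dotriacontanoate | CC1=CC[C@@H]2C(C)(C)[C@H](O[Si](C)(C)C(C)(C)C)CC[C@@]2(C)[C@@H]1CC/C(C)=C/COC(=O)CCCCCCCCCCCCCCCCCCCCCCCCCCCCCCCO[Si](C)(C)C(C)(C)C | intermediate
34 | CNP0253650.1, (13E)-ent-3β-hydroxylabda-7,13-dien-15-yl 32-hydroxydotriacontanoate (3R,5S,9R,10S) | CC1=CC[C@@H]2C(C)(C)[C@H](O)CC[C@@]2(C)[C@@H]1CC/C(C)=C/COC(=O)CCCCCCCCCCCCCCCCCCCCCCCCCCCCCCCO | target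

**Step count and risks**

Total step count: 20
Longest linear sequence: 12 steps (steps 1–5, 11–15, 19 and 20 from carvone; the side-chain branch through steps 6–15, 19 and 20 is equally long).

Steps most likely to fail:

Step 4. The tertiary radical may be reduced to an isopropyl group, or the aldehyde hydrosilylated, before ring closure. The alkoxy radical may also fragment back faster than it is reduced, and control of the C3 configuration could be incomplete. The fallback uses known chemistry, sets out from 6 and returns at 8. Markovnikov addition of dry HCl (Et2O, 0 °C) to the isopropenyl group, as in the classical hydrochlorination of carvone, should give the tertiary chloride F1. Hydration of its alkyne under the conditions of step 3 should give the chloro aldehyde F2. Slow addition of Bu3SnH with AIBN in refluxing benzene then generates the same C4 radical, which closes 6-exo onto the aldehyde through the same chair; the alkoxy radical is quenched at once by the stannane, and this tin-hydride cyclisation of an alkyl halide onto an aldehyde is an established route to cyclohexanols.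

Step 14. The Mitsunobu displacement at C7, which is shielded by the tetrasubstituted alkene, may stall or divert to elimination into a ring diene. The fallback sets out from 22 and returns at 25. Acylation with methyl chloroformate (pyridine, DMAP, CH2Cl2) should give the C7 methyl carbonate F3. Palladium-catalysed formate hydrogenolysis (Pd(acac)2, n-Bu3P, HCO2H/Et3N, THF, reflux) then lets zerovalent palladium ionise the carbonate anti to the leaving group and deliver hydride from the metal face to the more substituted allyl terminus C9. This places H9 anti to the C10 methyl and the alkene at C7=C8 without any inversion at C7.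

Step 13. Hydride may attack both faces of the flattened enone, and this poor facial selectivity would later scramble C9. The fallback sets out from 21 and returns at 22 and replaces substrate control by catalyst control. A CBS reduction with the (S)-configured 2-methyl-oxazaborolidine and catecholborane (toluene, −78 °C) should, by the usual model with the substituted alkene carbon C8 as the large group and the C6 methylene as the small one, deliver hydride to the face anti to the C10 methyl. This fallback makes no new compound (F0).

Further compounds
F1 | step 4 | tertiary chloride, the isopropenyl group of 6 turned into a 2-chloropropan-2-yl group | CC1=CC[C@H](C(C)(C)Cl)[C@@](C)(CC#C)C1=O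
F2 | step 4 | chloro aldehyde, the alkyne of F1 hydrated to a CH2CH2CHO arm | CC1=CC[C@H](C(C)(C)Cl)[C@@](C)(CCC=O)C1=O
F3 | step 14 | C7 methyl carbonate of 22 | CC=1[C@H](OC(=O)OC)C[C@@H]2C(C)(C)[C@H](O[Si](C)(C)C(C)(C)C)CC[C@@]2(C)C=1CC/C(C)=C/COCc3ccc(OC)cc3
F0 | step 13 | none | none
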